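**Retrosynthetic overview**
1. Feature: number the benzene ring C1 (CO2H), C2 (OH), C3 (H), C4 (OH), C5 (CH3), C6 (13-methyltetradecyl). The run C6–C1–C2–C3 then carries alkyl, carboxyl, oxygen and hydrogen in the same order as C6–C5–C4–C3 of a 4-alkoxy-2-pyranone-5-carboxylate. The remaining edge C4(O)–C5(CH3) is a propionate unit at the ketene acetal level.
2. Cutting arene bonds C5–C6 and C3–C4 gives a methoxypyranone ester and 1,1-dimethoxyprop-1-ene. These are joined by [4+2] cycloaddition, followed by loss of CO2 and MeOH.
3. Cutting pyranone bonds O1–C2 (enol lactonisation) and C5–C6 (C-acylation) gives dimethyl 3-oxopentanedioate and the chloride of 14-methylpentadecanoic acid.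
4. Ring order: the 2-pyranone ring is made first, and the benzene ring is made out of it in one operation. The end game only removes three O-methyl groups, the ester methyl last.

Key step: step 7

Assumption: 14-methylpentadecanoic acid 1 is bought as such. The target has no stereocentre, so no stereocontrol is needed anywhere.

**Step 1**
Reactants: 1 14-methylpentadecanoic acid
Product: 2 14-methylpentadecanoyl chloride
Conditions: (COCl)2, DMF (cat.), CH2Cl2, 0 °C to rt; concentrate
Reagents that add atoms: oxalyl chloride, O=C(Cl)C(=O)Cl
Why: DMF-catalysed (Vilsmeier-type) acid chloride formation, in which the saturated isoalkyl chain offers no competing site.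

**Step 2**
Reactants: 2 14-methylpentadecanoyl chloride; 3 dimethyl 3-oxopentanedioate
Product: 4 dimethyl 2-(14-methylpentadecanoyl)-3-oxopentanedioate
Conditions: 3 (1.2 equiv), MgCl2, pyridine, CH2Cl2, 0 °C; then 2, 0 °C to rt; cold 1 M HCl
Reagents that add atoms: none
Why: MgCl2/amine soft-enolisation C-acylation of a beta-keto ester, in which the magnesium chelate is acylated at carbon and the more acidic tricarbonyl product stays chelated, which should hold back O-acylation and a second acylation.

**Step 3**
Reactants: 4 dimethyl 2-(14-methylpentadecanoyl)-3-oxopentanedioate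
Product: 5 methyl 4-hydroxy-6-(13-methyltetradecyl)-2-oxo-2H-pyran-5-carboxylate
Conditions: conc. H2SO4, 0 °C to rt; pour on ice
Reagents that add atoms: none
Why: Acid-catalysed enol lactonisation (6-exo-trig), the only six-membered closure open to 4, in which the enol oxygen of the fatty ketone attacks the remote ester and methanol is lost, the same closure that forms isodehydroacetates in cold sulfuric acid.

**Step 4**
Reactants: 5 methyl 4-hydroxy-6-(13-methyltetradecyl)-2-oxo-2H-pyran-5-carboxylate
Product: 6 methyl 4-methoxy-6-(13-methyltetradecyl)-2-oxo-2H-pyran-5-carboxylate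
Conditions: Me2SO4, K2CO3, acetone, reflux
Reagents that add atoms: dimethyl sulfate, COS(=O)(=O)OC
Why: Williamson-type O-methylation of the acidic vinylogous acid, since the hard electrophile with K2CO3 in acetone is the standard way to obtain 4-methoxy-2-pyranones rather than 2-methoxy-4-pyranones or C3-methyl products.

**Step 5**
Reactants: 7 trimethyl orthopropionate
Product: 8 2-bromo-1,1,1-trimethoxypropane (racemic)
Conditions: Br2, pyridine, CH2Cl2, 0–10 °C; filter, distil under reduced pressure
Reagents that add atoms: bromine, BrBr
Why: Classical alpha-bromination of an orthoester through its small equilibrium share of ketene acetal, with pyridine binding the HBr that would otherwise cleave the orthoester.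

**Step 6**
Reactants: 8 2-bromo-1,1,1-trimethoxypropane
Product: 9 1,1-dimethoxyprop-1-ene
Conditions: Na sand (2.2 equiv), benzene, reflux; filter under N2, fractional distillation, store cold over K2CO3
Reagents that add atoms: none
Why: Boord-type reductive 1,2-elimination of bromide and methoxide, the classical entry to alkylketene acetals from alpha-bromo orthoesters, run under basic, acid-free conditions that the product tolerates.

**Step 7**
Reactants: 6 methyl 4-methoxy-6-(13-methyltetradecyl)-2-oxo-2H-pyran-5-carboxylate; 9 1,1-dimethoxyprop-1-ene
Product: 12 methyl 2,4-dimethoxy-5-methyl-6-(13-methyltetradecyl)benzoate, via bridged lactone cycloadduct 10 (not isolated), via cyclohexadiene dimethyl ketal 11 (not isolated)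
Conditions: 9 (10 equiv), mesitylene, base-washed sealed tube, Ar, 160 °C; crude with PPTS (cat.), toluene, 60 °C if 11 persists
Reagents that add atoms: none
Why: The electron-poor diene C3=C4–C5=C6 of 6 and the electron-rich alkene 9 undergo an inverse-electron-demand Diels–Alder reaction that should be strongly asynchronous: the nucleophilic CH(CH3) carbon of 9 bonds to pyranone C6, which is both the far end of the dienyl lactone and the beta carbon of the C5 acrylate, and the C(OMe)2 carbon closes onto C3 to give bridged lactone 10. Cycloreversion of 10 expels CO2 (retro-[4+2]) to leave cyclohexadiene ketal 11, and 1,2-elimination of methanol across C5–H/C4–OMe (arene numbering) gives the aromatic ring of 12. The closest known reaction type is the cycloaddition of coumalates and other alkoxycarbonyl-2-pyranones to ketene acetals and enol ethers, which ends in alkoxybenzoates carrying the donor para to a 5-ester; here it is applied to a less reactive 4-methoxy-6-alkyl member, hence the high temperature and the large excess of 9. The one ring closed, the benzene ring, arises by intermolecular [4+2] closure from four pyranone carbons and the two alkene carbons of 9. The stereocentres of 10 and 11 form as racemic epimer mixtures and are all erased on aromatisation, so neither facial nor endo/exo control is needed. The selectivity needed is regiochemical (CH3-bearing carbon to C6, oxygen-bearing carbon to C3) and rests on the matched polarisation of the partners; the 4-methoxy group sits on the central carbon of the developing C3–C4–C5 allyl anion, so it lowers the rate but should not redirect the attack.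

**Step 8**
Reactants: 12 methyl 2,4-dimethoxy-5-methyl-6-(13-methyltetradecyl)benzoate
Product: 13 methyl 2,4-dihydroxy-5-methyl-6-(13-methyltetradecyl)benzoate
Conditions: BBr3 (5 equiv), CH2Cl2, −78 °C to rt; ice-water
Reagents that add atoms: none
Why: Lewis-acid aryl methyl ether cleavage (O-coordination, then SN2 attack of bromide on methyl), helped at C2 by chelation to the ester carbonyl, while the hindered ester should survive and keep the carboxyl carbon safe from protodecarboxylation in this acidic step.

**Step 9**
Reactants: 13 methyl 2,4-dihydroxy-5-methyl-6-(13-methyltetradecyl)benzoate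
Product: 14 2,4-dihydroxy-5-methyl-6-(13-methyltetradecyl)benzoic acid
Conditions: NaSEt (6 equiv), DMF, Ar, 80 °C; 1 M HCl to pH 2–3 at 0 °C, EtOAc, evaporate below 30 °C
Reagents that add atoms: none
Why: SN2 dealkylation of the ester at its unhindered O-methyl carbon by thiolate (alkyl–oxygen cleavage), which avoids the carbonyl blocked by two ortho substituents and keeps the product as a carboxylate diphenoxide that resists ipso-protonation until the cold acidification.

**Compound list**
1 | 14-methylpentadecanoic acid | CC(C)CCCCCCCCCCCCC(=O)O | starting material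
2 | 14-methylpentadecanoyl chloride | CC(C)CCCCCCCCCCCCC(=O)Cl | intermediate
3 | dimethyl 3-oxopentanedioate | COC(=O)CC(=O)CC(=O)OC | starting material
4 | dimethyl 2-(14-methylpentadecanoyl)-3-oxopentanedioate (drawn as the triketo form, enolised in fact) | COC(=O)CC(=O)C(C(=O)OC)C(=O)CCCCCCCCCCCCC(C)C | intermediate
5 | methyl 4-hydroxy-6-(13-methyltetradecyl)-2-oxo-2H-pyran-5-carboxylate | COC(=O)C1=C(CCCCCCCCCCCCC(C)C)OC(=O)C=C1O | intermediate
6 | methyl 4-methoxy-6-(13-methyltetradecyl)-2-oxo-2H-pyran-5-carboxylate | COC(=O)C1=C(CCCCCCCCCCCCC(C)C)OC(=O)C=C1OC | intermediate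
7 | trimethyl orthopropionate (1,1,1-trimethoxypropane) | CCC(OC)(OC)OC | starting material
8 | 2-bromo-1,1,1-trimethoxypropane (racemic) | CC(Br)C(OC)(OC)OC | intermediate
9 | 1,1-dimethoxyprop-1-ene | CC=C(OC)OC | intermediate
10 | methyl 5,8,8-trimethoxy-7-methyl-1-(13-methyltetradecyl)-3-oxo-2-oxabicyclo[2.2.2]oct-5-ene-6-carboxylate (racemic, both C7 epimers) | O=C1OC2(CCCCCCCCCCCCC(C)C)C(C)C(OC)(OC)C1C(OC)=C2C(=O)OC | intermediate
11 | methyl 4,4,6-trimethoxy-3-methyl-2-(13-methyltetradecyl)cyclohexa-1,5-diene-1-carboxylate (racemic) | COC(=O)C1=C(CCCCCCCCCCCCC(C)C)C(C)C(OC)(OC)C=C1OC | intermediate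
12 | methyl 2,4-dimethoxy-5-methyl-6-(13-methyltetradecyl)benzoate | COC(=O)c1c(OC)cc(OC)c(C)c1CCCCCCCCCCCCC(C)C | intermediate
13 | methyl 2,4-dihydroxy-5-methyl-6-(13-methyltetradecyl)benzoate | COC(=O)c1c(O)cc(O)c(C)c1CCCCCCCCCCCCC(C)C | intermediate
14 | 2,4-dihydroxy-5-methyl-6-(13-methyltetradecyl)benzoic acid | Cc1c(O)cc(O)c(C(=O)O)c1CCCCCCCCCCCCC(C)C | target

**Totals**
Total step count: 9.
Longest linear sequence: 7 (steps 1, 2, 3, 4, 7, 8, 9).

**Steps most likely to fail**

Step 7.
- Risk: the donor at C4 and the alkyl group at C6 may slow bond formation at C6. Thermal oligomerisation of the ketene acetal could then take over. So could conjugate addition followed by opening of the lactone instead of closure at C3.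
- Fallback: this sets out from 2 and comes back at 13, building the ring by Michael–Claisen annulation instead. Acid chloride 2 is reduced with LiAlH(Ot-Bu)3 (THF, −78 °C) to 14-methylpentadecanal F1. Wittig olefination with 3-(triphenylphosphoranylidene)butan-2-one gives (E)-3,17-dimethyloctadec-3-en-2-one F2.
- Michael addition of dimethyl malonate (NaOMe, MeOH, reflux) and intramolecular Claisen condensation in the same pot give methyl 3-methyl-2-(13-methyltetradecyl)-4,6-dioxocyclohexane-1-carboxylate F3. This forms as a diastereomer mixture whose stereocentres are lost in the next operation. Bromination–dehydrobromination (Br2, DMF, 0 to 80 °C) aromatises F3 to 13, and step 9 follows.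

Step 9.
- Risk: the resorcylate may protodecarboxylate during the hot thiolate treatment or on acidification. The SN2 attack may also stall, because the doubly deprotonated ester expels a poor leaving group.
- Fallback: this sets out from 13 and comes back at 14, moving the ester cleavage to a neutral ring and making the last step a neutral hydrogenolysis. Williamson benzylation (BnBr, K2CO3, DMF, 60 °C) gives methyl 2,4-bis(benzyloxy)-5-methyl-6-(13-methyltetradecyl)benzoate F4. Hydrolysis with KOH in DMSO/H2O at 100 °C gives 2,4-bis(benzyloxy)-5-methyl-6-(13-methyltetradecyl)benzoic acid F5, which is not prone to decarboxylation. H2 over Pd/C in EtOAc at rt then releases 14.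

Step 3.
- Risk: in the strong acid, retro-Claisen loss of the fatty acyl group may compete with lactonisation of the waxy substrate. Hydrolysis and decarboxylation of the C5 ester may compete as well.
- Fallback: this sets out from 2 and comes back at 5, assembling the pyranone from the opposite pair of fragments. Decarboxylative acylation of potassium methyl malonate (KO2CCH2CO2Me, MgCl2, Et3N, MeCN, 0 °C to rt) with 2 gives methyl 16-methyl-3-oxoheptadecanoate F6. Cyclocondensation of its alpha carbon and enol oxygen with bis(2,4,6-trichlorophenyl) malonate (1 equiv, bromobenzene, reflux) closes the 4-hydroxy-2-pyranone 5 without strong acid.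

**Further compounds**
F1 | step 7 | 14-methylpentadecanal | CC(C)CCCCCCCCCCCCC=O
F2 | step 7 | (E)-3,17-dimethyloctadec-3-en-2-one | CC(=O)/C(C)=C/CCCCCCCCCCCCC(C)C
F3 | step 7 | methyl 3-methyl-2-(13-methyltetradecyl)-4,6-dioxocyclohexane-1-carboxylate (diastereomer mixture) | COC(=O)C1C(CCCCCCCCCCCCC(C)C)C(C)C(=O)CC1=O
F4 | step 9 | methyl 2,4-bis(benzyloxy)-5-methyl-6-(13-methyltetradecyl)benzoate | COC(=O)c1c(OCc2ccccc2)cc(OCc2ccccc2)c(C)c1CCCCCCCCCCCCC(C)C
F5 | step 9 | 2,4-bis(benzyloxy)-5-methyl-6-(13-methyltetradecyl)benzoic acid | OC(=O)c1c(OCc2ccccc2)cc(OCc2ccccc2)c(C)c1CCCCCCCCCCCCC(C)C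
F6 | step 3 | methyl 16-methyl-3-oxoheptadecanoate | COC(=O)CC(=O)CCCCCCCCCCCCC(C)C
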